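**Retrosynthetic overview**

1. Target 17 ⇐ hexa-O-benzyl-6,6'-dibromo dimer 16; one hydrogenolysis removes the six benzyl groups and the two C6 bromine caps.
2. 16 ⇐ C4(upper)–C8(lower) Friedel–Crafts bond between the 4-alkoxy 2,3-cis unit 15 (2S,3S) and the 2,3-trans unit 11 (2R,3S); bromine at C6 of both units leaves C8 as the only activated arene position.
3. 11 and 14 (→ 15) ⇐ one common (2S,3S)-epoxy phenol 10: anti 6-endo opening (inversion at C2) gives the lower unit, a new boron-relayed syn opening (retention at C2) gives the upper unit; C3 stays S in both.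
4. 10 ⇐ silyl ether 9 ⇐ Shi epoxidation of (E)-1,3-diarylpropene 8 ⇐ chalcone 4 ⇐ acetophenone 2 + aldehyde 3.
5. Ring order: rings A and B are bought; ring C of the lower unit and ring C of the upper unit are closed in parallel from 10; the interflavan bond is made last.

The target was read as ent-epifisetinidol-(4α→8)-fisetinidol: upper unit 2S,3S,4S (2,3-cis-3,4-trans), lower unit 2R,3S (2,3-trans).

Assumption: the chiral ketone catalysts (Shi ketone and its enantiomer) are treated as purchased catalysts, not as starting materials.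

**Route**

Step 1
Reactants: 1 1-[4-(benzyloxy)-2-hydroxyphenyl]ethan-1-one
Product: 2 1-[4-(benzyloxy)-5-bromo-2-hydroxyphenyl]ethan-1-one
Conditions: NBS (1.05 equiv), MeCN, 0 °C → rt
Reagents that add atoms: N-bromosuccinimide, O=C1CCC(=O)N1Br
Why: Electrophilic aromatic bromination goes to C5 (para to the chelated OH, ortho to OBn, meta to acetyl); this bromine becomes the C6 cap of both flavan units.

Step 2
Reactants: 2 1-[4-(benzyloxy)-5-bromo-2-hydroxyphenyl]ethan-1-one; 3 3,4-bis(benzyloxy)benzaldehyde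
Product: 4 (E)-1-[4-(benzyloxy)-5-bromo-2-hydroxyphenyl]-3-[3,4-bis(benzyloxy)phenyl]prop-2-en-1-one
Conditions: KOH (50% aq.), EtOH/THF, rt; then aq. HCl
Reagents that add atoms: none
Why: Claisen–Schmidt aldol condensation of a methyl ketone with a non-enolisable aldehyde, with E1cB dehydration giving the E-enone.

Step 3
Reactants: 4 (E)-1-[4-(benzyloxy)-5-bromo-2-hydroxyphenyl]-3-[3,4-bis(benzyloxy)phenyl]prop-2-en-1-one
Product: 7 5-(benzyloxy)-4-bromo-2-{(E)-3-[3,4-bis(benzyloxy)phenyl]prop-2-en-1-yl}phenol, via aryl ethyl carbonate 5 (not isolated), via o-quinone methide 6 (not isolated)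
Conditions: ClCO2Et, Et3N, THF, 0 °C; then NaBH4, H2O, 0 °C → rt
Reagents that add atoms: none
Why: Known reductive deoxygenation of 2'-hydroxychalcones: hydride reduces the ketone of 5, the alkoxide takes over the carbonate and 1,4-elimination gives quinone methide 6, which accepts a second hydride at the methide carbon and leaves the conjugated E-styrene untouched.

Step 4
Reactants: 7 5-(benzyloxy)-4-bromo-2-{(E)-3-[3,4-bis(benzyloxy)phenyl]prop-2-en-1-yl}phenol
Product: 8 {5-(benzyloxy)-4-bromo-2-[(E)-3-(3,4-bis(benzyloxy)phenyl)prop-2-en-1-yl]phenoxy}(tert-butyl)dimethylsilane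
Conditions: TBSCl, imidazole, DMF, rt
Reagents that add atoms: tert-butyldimethylsilyl chloride, CC(C)(C)[Si](C)(C)Cl
Why: Standard phenol silylation, so that the phenoxide is neither oxidised by the dioxirane nor opens the epoxide at pH 10.5 in the next step.

Step 5
Reactants: 8 {5-(benzyloxy)-4-bromo-2-[(E)-3-(3,4-bis(benzyloxy)phenyl)prop-2-en-1-yl]phenoxy}(tert-butyl)dimethylsilane
Product: 9 {5-(benzyloxy)-4-bromo-2-[((2S,3S)-3-(3,4-bis(benzyloxy)phenyl)oxiran-2-yl)methyl]phenoxy}(tert-butyl)dimethylsilane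
Conditions: L-fructose-derived Shi ketone (1,2:4,5-di-O-isopropylidene-β-L-erythro-2,3-hexodiulo-2,6-pyranose, 30 mol%), KHSO5 (as 2KHSO5·KHSO4·K2SO4), K2CO3, Bu4NHSO4 (cat.), MeCN/CH2(OMe)2/aq. Na2B4O7 buffer (pH 10.5), 0 °C
Reagents that add atoms: potassium peroxymonosulfate, [K+].[O-]S(=O)(=O)OO
Why: Shi asymmetric epoxidation (chiral dioxirane, spiro transition state): this ketone is the mirror image of the catalyst that gives (R,R)-epoxides from trans-β-alkylstyrenes, so both oxirane centres are set as S,S (expected 90–95% ee), and this is the only step that creates absolute configuration.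

Step 6
Reactants: 9 {5-(benzyloxy)-4-bromo-2-[((2S,3S)-3-(3,4-bis(benzyloxy)phenyl)oxiran-2-yl)methyl]phenoxy}(tert-butyl)dimethylsilane
Product: 10 5-(benzyloxy)-4-bromo-2-{[(2S,3S)-3-(3,4-bis(benzyloxy)phenyl)oxiran-2-yl]methyl}phenol
Conditions: TBAF (1.1 equiv), AcOH (1.2 equiv), THF, 0 °C, 20 min; cold pH 7 buffer wash; used at once without chromatography
Reagents that add atoms: none
Why: Fluoride-mediated cleavage of the aryl silyl ether; the AcOH buffer keeps the phenol protonated so no phenoxide opens the oxirane, and both oxirane centres are untouched.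

Step 7
Reactants: 10 5-(benzyloxy)-4-bromo-2-{[(2S,3S)-3-(3,4-bis(benzyloxy)phenyl)oxiran-2-yl]methyl}phenol
Product: 11 (2R,3S)-7-(benzyloxy)-2-[3,4-bis(benzyloxy)phenyl]-6-bromochroman-3-ol
Conditions: CSA (10 mol%), CH2Cl2, −20 °C
Reagents that add atoms: none
Why: Acid-catalysed 6-endo-tet epoxide opening: the phenol attacks the p-alkoxybenzylic oxirane carbon anti to the C–O bond (inversion → C2 = R) while the other oxirane carbon becomes C3 (S) unchanged, closing the 2,3-trans ring C.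

Step 8
Reactants: 10 5-(benzyloxy)-4-bromo-2-{[(2S,3S)-3-(3,4-bis(benzyloxy)phenyl)oxiran-2-yl]methyl}phenol
Product: 14 (2S,3S)-7-(benzyloxy)-2-[3,4-bis(benzyloxy)phenyl]-6-bromochroman-3-ol, via aryl borinate 12 (not isolated), via flavan-3-yl borinate 13 (not isolated)
Conditions: (C6F5)2BOH (20 mol%), 4 Å MS, toluene, −40 °C; aq. NaHCO3
Reagents that add atoms: none
Why: Proposed new method: the borinic acid condenses with the phenol of 10 to aryl borinate 12, whose Lewis-acidic boron binds the oxirane oxygen intramolecularly and ionises the p-alkoxybenzylic C–O bond; in the resulting borate/benzylic-cation pair the boron-bound aryloxide sits on the face the oxygen has just left and is handed back to C2 through a 5-membered SNi-like transition state with the aryl group equatorial, so C2 forms with retention (2S), C3 (S) is untouched, and the 2,3-cis ring C is released as borinate 13, which transesterifies with fresh 10 to turn the catalyst over; the closest known reaction type is boron-mediated aglycon delivery (1,2-cis-glycosylation of 1,2-anhydro sugars through boronic or borinic esters), which has not been applied to an intramolecular phenol-to-aryl-epoxide transfer or to 2,3-cis-flavan-3-ols.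

Step 9
Reactants: 14 (2S,3S)-7-(benzyloxy)-2-[3,4-bis(benzyloxy)phenyl]-6-bromochroman-3-ol
Product: 15 (2S,3S,4R)-7-(benzyloxy)-2-[3,4-bis(benzyloxy)phenyl]-6-bromo-4-(2-ethoxyethoxy)chroman-3-ol
Conditions: DDQ (2 equiv), EtOCH2CH2OH (10 equiv), CH2Cl2, rt
Reagents that add atoms: 2-ethoxyethanol, CCOCCO
Why: DDQ benzylic oxidation (hydride abstraction at C4, cation stabilised by the para 7-benzyloxy group and the ortho ring oxygen) with trapping by the alcohol trans to the axial 3-OH; the C4 configuration is lost again in step 10, so only the oxidation level matters.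

Step 10
Reactants: 15 (2S,3S,4R)-7-(benzyloxy)-2-[3,4-bis(benzyloxy)phenyl]-6-bromo-4-(2-ethoxyethoxy)chroman-3-ol; 11 (2R,3S)-7-(benzyloxy)-2-[3,4-bis(benzyloxy)phenyl]-6-bromochroman-3-ol
Product: 16 (2S,3S,4S)-7-(benzyloxy)-2-[3,4-bis(benzyloxy)phenyl]-6-bromo-4-{(2R,3S)-7-(benzyloxy)-2-[3,4-bis(benzyloxy)phenyl]-6-bromo-3-hydroxychroman-8-yl}chroman-3-ol
Conditions: 11 (3 equiv), TMSOTf (0.2 equiv), CH2Cl2, −78 → −40 °C
Reagents that add atoms: none
Why: Lewis-acid Friedel–Crafts alkylation through the C4 benzylic cation: bromine blocks C6 in both partners so the only activated arene carbon is C8, the arene adds anti to the axial 3-hydroxy group of the 2,3-cis unit to set C4 as S (3,4-trans), and the excess of 11 outcompetes self-condensation of 15.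

Step 11
Reactants: 16 (2S,3S,4S)-7-(benzyloxy)-2-[3,4-bis(benzyloxy)phenyl]-6-bromo-4-{(2R,3S)-7-(benzyloxy)-2-[3,4-bis(benzyloxy)phenyl]-6-bromo-3-hydroxychroman-8-yl}chroman-3-ol
Product: 17 (2S,3S,4S)-2-(3,4-dihydroxyphenyl)-4-[(2R,3S)-2-(3,4-dihydroxyphenyl)-3,7-dihydroxychroman-8-yl]chromane-3,7-diol
Conditions: H2 (1 atm), Pd(OH)2/C, Et3N (2.2 equiv), degassed THF/MeOH/H2O, rt
Reagents that add atoms: none
Why: Catalytic hydrogenolysis cleaves all six benzyl ethers and both aryl C–Br bonds in one operation, with Et3N taking up HBr so the acid-labile interflavan bond and all five stereocentres are untouched.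

**Compound list**

1 | 1-[4-(benzyloxy)-2-hydroxyphenyl]ethan-1-one | CC(=O)c1ccc(OCc2ccccc2)cc1O | starting material
2 | 1-[4-(benzyloxy)-5-bromo-2-hydroxyphenyl]ethan-1-one | CC(=O)c1cc(Br)c(OCc2ccccc2)cc1O | intermediate
3 | 3,4-bis(benzyloxy)benzaldehyde | O=Cc1ccc(OCc2ccccc2)c(OCc2ccccc2)c1 | starting material
4 | (E)-1-[4-(benzyloxy)-5-bromo-2-hydroxyphenyl]-3-[3,4-bis(benzyloxy)phenyl]prop-2-en-1-one | O=C(/C=C/c1ccc(OCc2ccccc2)c(OCc2ccccc2)c1)c1cc(Br)c(OCc2ccccc2)cc1O | intermediate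
5 | 5-(benzyloxy)-4-bromo-2-{(E)-3-[3,4-bis(benzyloxy)phenyl]prop-2-enoyl}phenyl ethyl carbonate | CCOC(=O)Oc1cc(OCc2ccccc2)c(Br)cc1C(=O)/C=C/c1ccc(OCc2ccccc2)c(OCc2ccccc2)c1 | intermediate
6 | (6E)-3-(benzyloxy)-4-bromo-6-{(E)-3-[3,4-bis(benzyloxy)phenyl]prop-2-en-1-ylidene}cyclohexa-2,4-dien-1-one | O=C1C=C(OCc2ccccc2)C(Br)=C\C1=C/C=C/c1ccc(OCc2ccccc2)c(OCc2ccccc2)c1 | intermediate
7 | 5-(benzyloxy)-4-bromo-2-{(E)-3-[3,4-bis(benzyloxy)phenyl]prop-2-en-1-yl}phenol | Oc1cc(OCc2ccccc2)c(Br)cc1C/C=C/c1ccc(OCc2ccccc2)c(OCc2ccccc2)c1 | intermediate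
8 | {5-(benzyloxy)-4-bromo-2-[(E)-3-(3,4-bis(benzyloxy)phenyl)prop-2-en-1-yl]phenoxy}(tert-butyl)dimethylsilane | CC(C)(C)[Si](C)(C)Oc1cc(OCc2ccccc2)c(Br)cc1C/C=C/c1ccc(OCc2ccccc2)c(OCc2ccccc2)c1 | intermediate
9 | {5-(benzyloxy)-4-bromo-2-[((2S,3S)-3-(3,4-bis(benzyloxy)phenyl)oxiran-2-yl)methyl]phenoxy}(tert-butyl)dimethylsilane | CC(C)(C)[Si](C)(C)Oc1cc(OCc2ccccc2)c(Br)cc1C[C@@H]1O[C@H]1c1ccc(OCc2ccccc2)c(OCc2ccccc2)c1 | intermediate
10 | 5-(benzyloxy)-4-bromo-2-{[(2S,3S)-3-(3,4-bis(benzyloxy)phenyl)oxiran-2-yl]methyl}phenol | Oc1cc(OCc2ccccc2)c(Br)cc1C[C@@H]1O[C@H]1c1ccc(OCc2ccccc2)c(OCc2ccccc2)c1 | intermediate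
11 | (2R,3S)-7-(benzyloxy)-2-[3,4-bis(benzyloxy)phenyl]-6-bromochroman-3-ol (2,3-trans) | O[C@H]1Cc2cc(Br)c(OCc3ccccc3)cc2O[C@@H]1c1ccc(OCc2ccccc2)c(OCc2ccccc2)c1 | intermediate
12 | 5-(benzyloxy)-4-bromo-2-{[(2S,3S)-3-(3,4-bis(benzyloxy)phenyl)oxiran-2-yl]methyl}phenyl bis(pentafluorophenyl)borinate | Fc1c(F)c(F)c(c(F)c1F)B(Oc1cc(OCc2ccccc2)c(Br)cc1C[C@@H]1O[C@H]1c1ccc(OCc2ccccc2)c(OCc2ccccc2)c1)c1c(F)c(F)c(F)c(F)c1F | intermediate
13 | (2S,3S)-7-(benzyloxy)-2-[3,4-bis(benzyloxy)phenyl]-6-bromochroman-3-yl bis(pentafluorophenyl)borinate | Fc1c(F)c(F)c(c(F)c1F)B(O[C@H]1Cc2cc(Br)c(OCc3ccccc3)cc2O[C@H]1c1ccc(OCc2ccccc2)c(OCc2ccccc2)c1)c1c(F)c(F)c(F)c(F)c1F | intermediate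
14 | (2S,3S)-7-(benzyloxy)-2-[3,4-bis(benzyloxy)phenyl]-6-bromochroman-3-ol (2,3-cis) | O[C@H]1Cc2cc(Br)c(OCc3ccccc3)cc2O[C@H]1c1ccc(OCc2ccccc2)c(OCc2ccccc2)c1 | intermediate
15 | (2S,3S,4R)-7-(benzyloxy)-2-[3,4-bis(benzyloxy)phenyl]-6-bromo-4-(2-ethoxyethoxy)chroman-3-ol (2,3-cis-3,4-trans) | C(c1ccccc1)Oc1c(Br)cc2c(c1)O[C@@H](c1ccc(OCc3ccccc3)c(OCc3ccccc3)c1)[C@@H](O)[C@@H]2OCCOCC | intermediate
16 | (2S,3S,4S)-7-(benzyloxy)-2-[3,4-bis(benzyloxy)phenyl]-6-bromo-4-{(2R,3S)-7-(benzyloxy)-2-[3,4-bis(benzyloxy)phenyl]-6-bromo-3-hydroxychroman-8-yl}chroman-3-ol | C(c1ccccc1)Oc1c(Br)cc2c(c1)O[C@@H](c1ccc(OCc3ccccc3)c(OCc3ccccc3)c1)[C@@H](O)[C@@H]2c1c(OCc3ccccc3)c(Br)cc2c1O[C@H](c1ccc(OCc3ccccc3)c(OCc3ccccc3)c1)[C@@H](O)C2 | intermediate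
17 | (2S,3S,4S)-2-(3,4-dihydroxyphenyl)-4-[(2R,3S)-2-(3,4-dihydroxyphenyl)-3,7-dihydroxychroman-8-yl]chromane-3,7-diol (CNP0189433.2) | Oc1ccc2c(c1)O[C@@H](c1ccc(O)c(O)c1)[C@@H](O)[C@@H]2c1c(O)ccc2c1O[C@H](c1ccc(O)c(O)c1)[C@@H](O)C2 | target

**Step count and risk**

Total steps: 11. Longest linear sequence: 10 (steps 1–6, 8, 9, 10, 11); the lower-unit branch is steps 1–7, 10, 11. Epoxy phenol 10 is split roughly 3:1 between steps 7 and 8 to match the excess of 11 used in step 10. Joining two units of about 90–95% ee also upgrades enantiopurity, because the minor enantiomers end up mainly in diastereomeric dimers that are removed by chromatography of 16.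

The three steps most likely to fail:

Step 8 (the new syn-selective ring closure). The risks are a background anti opening by unbound phenol (which gives 11), a hydride-shift rearrangement of the benzylic cation to the 1,3-diarylpropan-2-one, and slow catalyst turnover. The fallback uses known chemistry, sets out from alkene 8 and comes back at 14. Epoxidise 8 under the conditions of step 5 but with the D-fructose-derived Shi ketone to obtain the enantiomeric (2R,3R)-epoxide F1. Desilylate it as in step 6 to the free epoxy phenol F2 (used crude) and cyclise with CSA as in step 7 to the (2S,3R)-2,3-trans-flavan-3-ol F3. Oxidise with Dess–Martin periodinane to the (2S)-flavan-3-one F4, then reduce with LiBH(s-Bu)3 at −78 °C; hydride enters anti to the C2 aryl group and gives the 2,3-cis alcohol 14. This costs four extra steps and the second catalyst enantiomer.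

Step 9 (DDQ oxidation at C4). Ring A has no 5-oxygen and carries bromine, so hydride abstraction may instead occur at C2–H (activated by ring B and O1) or be too slow. The fallback sets out from 14 and comes back at 16, replacing both the quinone oxidation and the 4-alkoxy leaving group. Acetylate 14 (Ac2O, pyridine) to the 3-O-acetate F5. Acetoxylate C4 with Pb(OAc)4 in benzene at 60 °C, a benzylic acetoxylation of the kind used on peralkylated flavan-3-ols, to the 3,4-trans diacetate F6. Couple F6 with 11 under BF3·OEt2 (CH2Cl2, −40 °C); the 3-acetoxy group bridges the C4 cation as a dioxolanylium ion and enforces 3,4-trans entry of the arene, giving the 3-O-acetyl dimer F7. K2CO3/MeOH then frees the 3-hydroxy group to give 16.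

Step 10 (Friedel–Crafts coupling at C8). C8 lies between two ether oxygens and is deactivated by the meta bromine, so ring B positions of 11 or C8 of 15 may compete. The fallback sets out from 11 (with 15) and comes back at 16; it makes the coupling intramolecular through a temporary diester tether between the two 3-hydroxy groups, a known tactic for procyanidin dimers. Open glutaric anhydride with 11 (DMAP, pyridine) to the hemiglutarate F8. Esterify F8 with the 3-hydroxy group of 15 (DCC, DMAP) to the mixed glutarate diester F9. Cyclise with TMSOTf at high dilution (CH2Cl2, 1 mM, −40 °C) to the macrocyclic 4→8 dimer F10, then cleave the tether with i-Bu2AlH to reach 16.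

**Further compounds**

F1 | step 8 | {5-(benzyloxy)-4-bromo-2-[((2R,3R)-3-(3,4-bis(benzyloxy)phenyl)oxiran-2-yl)methyl]phenoxy}(tert-butyl)dimethylsilane | CC(C)(C)[Si](C)(C)Oc1cc(OCc2ccccc2)c(Br)cc1C[C@H]1O[C@@H]1c1ccc(OCc2ccccc2)c(OCc2ccccc2)c1
F2 | step 8 | 5-(benzyloxy)-4-bromo-2-{[(2R,3R)-3-(3,4-bis(benzyloxy)phenyl)oxiran-2-yl]methyl}phenol | Oc1cc(OCc2ccccc2)c(Br)cc1C[C@H]1O[C@@H]1c1ccc(OCc2ccccc2)c(OCc2ccccc2)c1
F3 | step 8 | (2S,3R)-7-(benzyloxy)-2-[3,4-bis(benzyloxy)phenyl]-6-bromochroman-3-ol | O[C@@H]1Cc2cc(Br)c(OCc3ccccc3)cc2O[C@H]1c1ccc(OCc2ccccc2)c(OCc2ccccc2)c1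
F4 | step 8 | (2S)-7-(benzyloxy)-2-[3,4-bis(benzyloxy)phenyl]-6-bromochroman-3-one | O=C1Cc2cc(Br)c(OCc3ccccc3)cc2O[C@H]1c1ccc(OCc2ccccc2)c(OCc2ccccc2)c1
F5 | step 9 | (2S,3S)-7-(benzyloxy)-2-[3,4-bis(benzyloxy)phenyl]-6-bromochroman-3-yl acetate | CC(=O)O[C@H]1Cc2cc(Br)c(OCc3ccccc3)cc2O[C@H]1c1ccc(OCc2ccccc2)c(OCc2ccccc2)c1
F6 | step 9 | (2S,3R,4R)-7-(benzyloxy)-2-[3,4-bis(benzyloxy)phenyl]-6-bromochromane-3,4-diyl diacetate (2,3-cis-3,4-trans) | C(c1ccccc1)Oc1c(Br)cc2c(c1)O[C@@H](c1ccc(OCc3ccccc3)c(OCc3ccccc3)c1)[C@@H](OC(C)=O)[C@@H]2OC(C)=O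
F7 | step 9 | (2S,3S,4S)-7-(benzyloxy)-2-[3,4-bis(benzyloxy)phenyl]-6-bromo-4-{(2R,3S)-7-(benzyloxy)-2-[3,4-bis(benzyloxy)phenyl]-6-bromo-3-hydroxychroman-8-yl}chroman-3-yl acetate | C(c1ccccc1)Oc1c(Br)cc2c(c1)O[C@@H](c1ccc(OCc3ccccc3)c(OCc3ccccc3)c1)[C@@H](OC(C)=O)[C@@H]2c1c(OCc3ccccc3)c(Br)cc2c1O[C@H](c1ccc(OCc3ccccc3)c(OCc3ccccc3)c1)[C@@H](O)C2
F8 | step 10 | 5-{[(2R,3S)-7-(benzyloxy)-2-(3,4-bis(benzyloxy)phenyl)-6-bromochroman-3-yl]oxy}-5-oxopentanoic acid | OC(=O)CCCC(=O)O[C@H]1Cc2cc(Br)c(OCc3ccccc3)cc2O[C@@H]1c1ccc(OCc2ccccc2)c(OCc2ccccc2)c1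
F9 | step 10 | mixed pentanedioate diester of O3 of 11 and O3 of 15 | C(c1ccccc1)Oc1c(Br)cc2c(c1)O[C@@H](c1ccc(OCc3ccccc3)c(OCc3ccccc3)c1)[C@@H](OC(=O)CCCC(=O)O[C@H]1Cc3cc(Br)c(OCc4ccccc4)cc3O[C@@H]1c1ccc(OCc3ccccc3)c(OCc3ccccc3)c1)[C@@H]2OCCOCC
F10 | step 10 | macrocyclic pentanedioate diester bridging the two 3-oxygens of 16 | C(c1ccccc1)Oc1c(Br)cc2c(c1)O[C@@H](c1ccc(OCc3ccccc3)c(OCc3ccccc3)c1)[C@@H](OC(=O)CCCC(=O)O5)[C@@H]2c1c(OCc3ccccc3)c(Br)cc2c1O[C@H](c1ccc(OCc3ccccc3)c(OCc3ccccc3)c1)[C@@H]5C2
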